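## Structural features

The target is one heavily oxygenated cyclohexanone. Its ring atoms are numbered C1 (quaternary tertiary carbinol that also carries the exocyclic C7H2–OBz), C2 (ketone), C3 (the only methylene), C4 (secondary OH), C5 (secondary benzoate) and C6 (secondary OH). The four stereocentres C4, C5, C6 and C1 are contiguous, (1S,4R,5R,6S) in this numbering: the C1 and C6 hydroxyls are cis, the C5 benzoate is trans to the C6 hydroxyl and cis to the C4 hydroxyl. C4–OH is β to the ketone, so dehydration to the conjugated enone is the main decomposition path under base, heat or strong acid, and the C1 carbinol is an α-ketol that is safest kept protected until the end. The C5 benzoate lies between two free hydroxyls and can migrate under base. The real difficulty is the quaternary C1 with its three different oxygenated carbon arms, together with telling five oxygens apart so that only O5 and O7 are acylated and only C2 is at the ketone level. The key step uses the fact that C2 lies between the quaternary C1 and the one unoxygenated carbon C3: C2 enters as a nitronate carbon (an acyl anion equivalent) and C3–C4=C5 as an allyl unit, so that forming C2–C3 closes the ring and leaves the C4=C5 alkene where the cis C4/C5 diol is needed.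

## Logic of the disconnections

25 to 24: O1 and O6 are joined in an isopropylidene ketal, so the last forward step cuts the two ketal C–O bonds. This keeps the α-ketol and the C6 hydroxyl masked while the ketone and the C5 ester are installed, and leaves a single deprotection at the end. The demand is a hydrolysis mild enough not to dehydrate the β-hydroxy ketone or move the C5 benzoate.

24 to 22 and 3: the O5–acyl bond is cut, exposing the cis C4/C5 diol. The gain is a symmetrical origin (an alkene) for the two oxygens. The demand is that the forward acylation distinguishes equatorial O5 from axial O4 without base strong enough to eliminate O4.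

22 to 20: the C2 carbonyl is traced to a C2 nitro group; no skeletal bond is cut. The nitro group is what makes C2 a carbon nucleophile earlier on. The demand is a Nef reaction that tolerates a benzoate, a ketal oxygen β to the nitronate and two free carbinols.

20 to 19: the C4–O and C5–O bonds are cut together, giving the ring alkene. Two stereocentres are removed in one operation. The forward addition must be syn and come from the face opposite the dioxolane.

19 to 17: the C2–C3 ring bond is cut, opening the carbocycle to an acyclic nitromethyl compound with a Z-allylic carbonate. This is the strategic cut: it removes the ring and leaves a chain whose stereocentres are only C1 and C6. The forward step needs the nitronate to attack the distal allyl terminus, and needs CH2NO2 and the alkenyl arm cis on the dioxolane.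

17 to 16 and 3, then 16 to 14 and 15: the two O–acyl bonds at O7 (benzoate) and at the allylic oxygen (carbonate) are cut. The gain is a simple diol. The demand is that the forward acylations differentiate an unhindered allylic primary hydroxyl from a neopentyl-type primary hydroxyl.

14 to 13, then 13 to 11 and 12: the allylic alcohol is traced to the Z-enoate and the C4=C5 bond is cut to an aldehyde and a two-carbon ylide. This brings in C3 and C4 in one step. The olefination must be Z-selective and must not deprotonate the nitromethyl group, which restricts it to a stabilised ylide and makes the hydride reduction (and loss of the O7 ester) unavoidable.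

11 to 10, 9, 8, 7 and 6: no skeletal bond is cut. The C5 aldehyde is traced to the primary alcohol, and the ketal is moved from O1/O6 back to O5/O6. The 5,6-ketal is needed at the stage of 4 for stereocontrol, the 1,6-ketal later to block retro-Henry cleavage and to hold C2 and C5 cis. The demand is a reliable relay: hydrolysis, masking of O5, ketalisation of the only remaining diol, unmasking, base-free oxidation.

6 to 4 and 5: the C1–C2 bond is cut (Henry disconnection). This removes the quaternary stereocentre and leaves a ketone with one stereocentre. The forward addition must occur on the ketone face dictated by the adjacent dioxolane.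

4 to 2 and 3, then 2 to 1: the O7–acyl bond and the ketal C–O bonds are cut. Compound 1 supplies C7, C1, C6, C5 and the C6 configuration. The ketalisation must take the 3,4-diol and leave the C7 hydroxyl free.

## Other disconnections considered

Alternative 1: The ring is cut at C2–C3 and C1–C6, back to furan A1 and 2-bromoacrolein A2. The forward key step is a [4+2] cycloaddition under a tryptophan-derived B-butyl oxazaborolidine (a chiral boron Lewis acid), giving the oxa-bridged adduct A3 with the formyl group exo.
- In its favour: two ring bonds, the carbocycle, the quaternary C1 and the C6–O stereocentre arise in one catalytic step from bulk chemicals. The formyl carbon is C7, and replacing bromine by oxygen with inversion through a spiro-epoxide would put the C1 oxygen cis to the bridge oxygen on C6, as required. The C4=C5 alkene is already present.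
- Against it here: the bridge also puts an oxygen on C3, the one ring carbon that is unoxygenated in 25, while C2, which must become the ketone, arrives as a methylene. A bridge opening by elimination followed by regioselective oxygenation at C2 (a 1,2-transposition) would be needed. Osmylation of the intact bicycle is expected from the exo face, syn to the bridge, which would place O4 and O5 cis to O6 and not trans, so the order of later events is constrained. Furan adducts are also prone to cycloreversion.
- Configuration: A3 has to be the (1S,2S,4S) antipode shown in the block below. The mirror-image adduct carries the wrong configuration at C6 and would lead to the enantiomer of 25.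
- Comparison: the cycloaddition is the cleaner step mechanistically (concerted, no base, no epimerisable nitro compound). On absolute stereocontrol it is the better of the two, being catalyst-controlled where step 3 depends on substrate bias. On step economy to the ring it is far better (one step against thirteen), but the oxygen pattern is off by one carbon and the corrective steps would probably use up that lead. The chosen plan delivers every ring carbon at the right oxidation level directly after ring closure.

Alternative 2: The ring is cut at C5=C6, back to the 1,7-diene A4 with vinyl groups on C1 and C4. The forward key step is ring-closing metathesis with the second-generation Grubbs catalyst RuCl2(H2IMes)(PCy3)(=CHPh), which expels the two terminal methylene carbons and gives cyclohexenol A5. A5 would then be epoxidised on the face of the C1 hydroxyl and opened at C5 by a benzoate nucleophile.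
- In its favour: closure of a six-membered ring by metathesis is among the most dependable ring closures, is neutral and puts no stereocentre at risk. The epoxide opening would install the C5 benzoate and the trans C6 hydroxyl in one step, so no diol has to be differentiated; on this point it is better than step 16 of the chosen plan.
- Against it here: C1, C4 and the C2 carbinol must all be set in the open chain before the ring exists. C2 arrives as a protected alcohol, so late in the route the dioxane ketal must be removed, O7 benzoylated and the C2 hydroxyl oxidised in the presence of the C6 hydroxyl, which needs extra protecting-group steps. The regiochemistry of the epoxide opening (C5 against C6) rests on conformational control.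
- Comparison: the ring-forming step is the equal or the better of the palladium cyclization in reliability (no Z-alkene requirement, no nitronate). The chosen plan is better after ring closure, because the nitro group becomes the C2 ketone without touching any carbinol, and it needs fewer steps between ring closure and 25 (four). Overall step counts would be similar.

Alternative 3: The ring is cut at C3–C4, back to the branched 6-deoxyhex-5-enopyranoside A6. The forward key step is a Ferrier carbocyclization: catalytic Hg(OCOCF3)2 (divalent mercury) in aqueous acetone hydrates the exocyclic enol ether, the ring opens to a 1,5-dicarbonyl compound, and the C3 mercurio-enolate adds to the C4 aldehyde to give A7, which is identical with 24.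
- In its favour: the C2 ketone, the C3 methylene and the C4 carbinol are formed directly in their final relationship. The product is the penultimate compound of the chosen route, so no Nef reaction, osmylation or tin step follows; this endgame is better than the chosen one. The usual preference of the reaction for a new hydroxyl trans to the oxygen two carbons away (here O6) corresponds to the required C4 configuration.
- Against it here: A6 is a sugar with a quaternary, branched C1 next to the enol ether. Making it from a hexopyranoside needs selective protection, oxidation at the branching carbon, a stereocontrolled one-carbon branching and an iodination/elimination, probably ten steps or more, in a configurational series that is not a cheap sugar. The β-hydroxy ketone is formed under Lewis-acidic aqueous conditions where dehydration competes, and a mercury salt is used.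
- Comparison: both plans take C5 and C6 from the chiral pool. The Ferrier route sets C4 during ring closure under kinetic control, whereas the chosen plan sets C4 and C5 together by a syn osmylation whose facial sense is fixed by the bicycle. On step economy after the key step alternative 3 is better; before it, it is longer.

Key step: step 13

Remark: C2 of 19 and 20 is an epimerisable nitro-bearing centre that becomes the carbonyl carbon in step 15. Both are drawn and named as the epimer with nitro trans to the C1 oxygen and are expected as mixtures with the other epimer, which is without consequence.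

## Steps

Step 1
Reactants: 1 L-erythrulose
Product: 2 1-[(4S)-2,2-dimethyl-1,3-dioxolan-4-yl]-2-hydroxyethan-1-one (3,4-O-isopropylidene-L-erythrulose)
Conditions: 2,2-dimethoxypropane, TsOH·H2O (cat.), acetone, rt
Reagents that add atoms: 2,2-dimethoxypropane, COC(C)(C)OC
Why: Acid-catalysed transketalisation; the vicinal 3,4-diol closes the five-membered dioxolane in preference to a six-membered ring through O1 and O3, which leaves only the C7 hydroxyl free, and the C6 stereocentre is not touched.

Step 2
Reactants: 2 3,4-O-isopropylidene-L-erythrulose; 3 benzoyl chloride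
Product: 4 2-[(4S)-2,2-dimethyl-1,3-dioxolan-4-yl]-2-oxoethyl benzoate
Conditions: BzCl, pyridine, CH2Cl2, 0 °C
Reagents that add atoms: benzoyl chloride (3), O=C(Cl)c1ccccc1
Why: Acylation of the only free hydroxyl with an acid chloride and pyridine; the ester blocks O7 through the protecting-group relay of steps 4 to 9.

Step 3
Reactants: 4 2-[(4S)-2,2-dimethyl-1,3-dioxolan-4-yl]-2-oxoethyl benzoate; 5 nitromethane
Product: 6 (2S)-2-[(4S)-2,2-dimethyl-1,3-dioxolan-4-yl]-2-hydroxy-3-nitropropyl benzoate
Conditions: MeNO2 (solvent), Et3N (0.2 equiv), 0 °C to rt; AcOH quench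
Reagents that add atoms: nitromethane (5), C[N+](=O)[O-]
Why: Henry (nitroaldol) addition to an electron-poor α,α′-dioxygenated ketone under a catalytic, non-chelating amine base; in the Felkin–Anh (polar) or Cornforth arrangement the ring C–O bond on C6 is turned away from the incoming nucleophile, which should place CH2NO2 on the face that makes C1 (S), with nitromethyl and the future C5 on the same side of the C1–C6 bond. The C1 epimers are separable diastereomers, and the acid quench before concentration prevents retro-Henry loss.

Step 4
Reactants: 6 (2S)-2-[(4S)-2,2-dimethyl-1,3-dioxolan-4-yl]-2-hydroxy-3-nitropropyl benzoate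
Product: 7 (2S,3S)-2,3,4-trihydroxy-2-(nitromethyl)butyl benzoate
Conditions: AcOH–H2O (4:1), 40 °C
Reagents that add atoms: none
Why: Aqueous acid hydrolysis of the terminal isopropylidene ketal; an acidic medium is chosen because base would trigger retro-Henry cleavage of the free β-nitro tertiary alcohol and benzoate migration.

Step 5
Reactants: 7 (2S,3S)-2,3,4-trihydroxy-2-(nitromethyl)butyl benzoate
Product: 8 (2S,3S)-4-[(tert-butyldimethylsilyl)oxy]-2,3-dihydroxy-2-(nitromethyl)butyl benzoate
Conditions: TBSCl (1.05 equiv), imidazole, CH2Cl2, −20 to 0 °C
Reagents that add atoms: tert-butyl(chloro)dimethylsilane, CC(C)(C)[Si](C)(C)Cl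
Why: Sterically controlled silylation of the single primary hydroxyl over the secondary and tertiary ones; it masks O5 so that the only 1,2-diol left is the C1/C6 pair.

Step 6
Reactants: 8 (2S,3S)-4-[(tert-butyldimethylsilyl)oxy]-2,3-dihydroxy-2-(nitromethyl)butyl benzoate
Product: 9 [(4S,5S)-5-{[(tert-butyldimethylsilyl)oxy]methyl}-2,2-dimethyl-4-(nitromethyl)-1,3-dioxolan-4-yl]methyl benzoate
Conditions: 2-methoxypropene, PPTS (cat.), CH2Cl2, 0 °C to rt
Reagents that add atoms: 2-methoxypropene, COC(C)=C
Why: Ketalisation of the only free diol with an enol ether under mild acid; the new dioxolane ties O1 to O6, which blocks retro-Henry cleavage for the rest of the route and holds CH2NO2 and the C5 arm cis on a five-membered ring.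

Step 7
Reactants: 9 [(4S,5S)-5-{[(tert-butyldimethylsilyl)oxy]methyl}-2,2-dimethyl-4-(nitromethyl)-1,3-dioxolan-4-yl]methyl benzoate
Product: 10 [(4S,5S)-5-(hydroxymethyl)-2,2-dimethyl-4-(nitromethyl)-1,3-dioxolan-4-yl]methyl benzoate
Conditions: HF·pyridine, pyridine, THF, 0 °C to rt
Reagents that add atoms: none
Why: Fluoride cleavage of the primary silyl ether under buffered, slightly acidic conditions that leave benzoate, ketal and the acidic nitro group alone; a basic fluoride source would generate the nitronate.

Step 8
Reactants: 10 [(4S,5S)-5-(hydroxymethyl)-2,2-dimethyl-4-(nitromethyl)-1,3-dioxolan-4-yl]methyl benzoate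
Product: 11 [(4S,5R)-5-formyl-2,2-dimethyl-4-(nitromethyl)-1,3-dioxolan-4-yl]methyl benzoate
Conditions: Dess–Martin periodinane, CH2Cl2, 0 °C to rt
Reagents that add atoms: none
Why: Dess–Martin oxidation of the primary alcohol to the aldehyde without base, so that neither epimerisation at C6 nor nitroaldol self-condensation of the nitro aldehyde is triggered; 11 is used directly.

Step 9
Reactants: 11 [(4S,5R)-5-formyl-2,2-dimethyl-4-(nitromethyl)-1,3-dioxolan-4-yl]methyl benzoate; 12 methyl (triphenyl-λ5-phosphanylidene)acetate
Product: 13 methyl (2Z)-3-[(4S,5S)-5-[(benzoyloxy)methyl]-2,2-dimethyl-5-(nitromethyl)-1,3-dioxolan-4-yl]prop-2-enoate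
Conditions: Ph3P=CHCO2Me, MeOH, 0 °C
Reagents that add atoms: methyl (triphenyl-λ5-phosphanylidene)acetate (12), COC(=O)C=P(c1ccccc1)(c1ccccc1)c1ccccc1
Why: Wittig olefination with a stabilised ylide, which is too weakly basic to deprotonate the nitromethyl group; in methanol, α-alkoxy aldehydes of the dioxolane type are expected to give mainly the Z-enoate, and the minor E isomer is removed by chromatography.

Step 10
Reactants: 13 methyl (2Z)-3-[(4S,5S)-5-[(benzoyloxy)methyl]-2,2-dimethyl-5-(nitromethyl)-1,3-dioxolan-4-yl]prop-2-enoate
Product: 14 (2Z)-3-[(4S,5S)-5-(hydroxymethyl)-2,2-dimethyl-5-(nitromethyl)-1,3-dioxolan-4-yl]prop-2-en-1-ol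
Conditions: iBu2AlH (6 equiv), CH2Cl2, −78 °C; aq. potassium sodium tartrate
Reagents that add atoms: none
Why: 1,2-Reduction of the conjugated ester by the aluminium hydride gives the allylic alcohol with the Z geometry intact; the O7 benzoate, having served as protecting group, is reduced off in the same operation, and the aliphatic nitro group is tolerated at −78 °C.

Step 11
Reactants: 14 (2Z)-3-[(4S,5S)-5-(hydroxymethyl)-2,2-dimethyl-5-(nitromethyl)-1,3-dioxolan-4-yl]prop-2-en-1-ol; 15 methyl chloroformate
Product: 16 (2Z)-3-[(4S,5S)-5-(hydroxymethyl)-2,2-dimethyl-5-(nitromethyl)-1,3-dioxolan-4-yl]prop-2-en-1-yl methyl carbonate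
Conditions: ClCO2Me (1.05 equiv), pyridine, CH2Cl2, −40 °C
Reagents that add atoms: methyl chloroformate (15), COC(=O)Cl
Why: Chemoselective acylation with a chloroformate; the unhindered allylic primary hydroxyl should react well before the neopentyl-type C7 hydroxyl on the quaternary carbon, so one equivalent at low temperature should give the allylic monocarbonate.

Step 12
Reactants: 16 (2Z)-3-[(4S,5S)-5-(hydroxymethyl)-2,2-dimethyl-5-(nitromethyl)-1,3-dioxolan-4-yl]prop-2-en-1-yl methyl carbonate; 3 benzoyl chloride
Product: 17 [(4S,5S)-5-{(1Z)-3-[(methoxycarbonyl)oxy]prop-1-en-1-yl}-2,2-dimethyl-4-(nitromethyl)-1,3-dioxolan-4-yl]methyl benzoate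
Conditions: BzCl, pyridine, DMAP (cat.), CH2Cl2, 0 °C to rt
Reagents that add atoms: benzoyl chloride (3), O=C(Cl)c1ccccc1
Why: DMAP-catalysed benzoylation of the remaining hindered primary alcohol; this is the C7 benzoate of the target, and no other hydroxyl is present.

Step 13
Reactants: 17 [(4S,5S)-5-{(1Z)-3-[(methoxycarbonyl)oxy]prop-1-en-1-yl}-2,2-dimethyl-4-(nitromethyl)-1,3-dioxolan-4-yl]methyl benzoate
Product: 19 [(3aS,4S,7aS)-2,2-dimethyl-4-nitro-3a,4,5,7a-tetrahydro-1,3-benzodioxol-3a-yl]methyl benzoate, via allylpalladium nitronate zwitterion 18 (not isolated)
Conditions: Pd(PPh3)4 (5 mol %), THF (0.02 M), 40 °C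
Reagents that add atoms: none
Why: Zerovalent palladium adds oxidatively to the Z-allylic carbonate with inversion, CO2 is lost, and the methoxide so released removes a proton from the nitromethyl group (the most acidic site), giving the anti-configured allylpalladium cation paired with its own nitronate, 18; the closest known reaction type is the intramolecular Tsuji–Trost allylic alkylation of nitroalkanes with allylic carbonates under neutral conditions. The soft nitronate carbon C2 attacks the distal allyl terminus C3 on the face opposite to palladium, forming C2–C3 and closing the six-membered carbocycle in the endo mode with respect to the allyl unit, so that all three allyl carbons lie in the ring and C4=C5 is the ring alkene. Attack at the proximal terminus C5 would give a vinylcyclobutane and is excluded by ring strain, and O-allylation of the nitronate is reversible under palladium catalysis and should drain into the C-alkylated product. The Z geometry of 17 is essential: it delivers the anti allyl complex in which C3 can reach C2, whereas a syn complex could close only to a trans-cyclohexene. The cis relationship of CH2NO2 and the alkenyl arm on the dioxolane holds the two reacting carbons on the same side, so the ring closes as the cis-fused bicycle. The only new stereocentre, C2, is under thermodynamic control (the product is still a C–H acidic nitroalkane) and is erased in step 15, so either epimer serves. The ketal prevents retro-Henry cleavage, and because base is generated only as fast as the allyl complex forms, the C7 benzoate and the β-alkoxy nitronate are not exposed to free alkoxide.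

Step 14
Reactants: 19 [(3aS,4S,7aS)-2,2-dimethyl-4-nitro-3a,4,5,7a-tetrahydro-1,3-benzodioxol-3a-yl]methyl benzoate
Product: 20 [(3aS,4S,6R,7R,7aS)-6,7-dihydroxy-2,2-dimethyl-4-nitrohexahydro-1,3-benzodioxol-3a-yl]methyl benzoate
Conditions: OsO4 (2 mol %), NMO, acetone–H2O (4:1), rt
Reagents that add atoms: OsO4, O=[Os](=O)(=O)=O; N-methylmorpholine N-oxide, C[N+]1([O-])CCOCC1; water, O
Why: Catalytic osmylation (Upjohn dihydroxylation) is a suprafacial syn addition; the reagent should approach C4=C5 anti to the allylic C6–O bond and from the convex face of the cis-fused bicycle, away from the dioxolane, which sets C4 (R) and C5 (R) with both new hydroxyls trans to O6.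

Step 15
Reactants: 20 [(3aS,4S,6R,7R,7aS)-6,7-dihydroxy-2,2-dimethyl-4-nitrohexahydro-1,3-benzodioxol-3a-yl]methyl benzoate
Product: 22 [(3aS,6R,7R,7aS)-6,7-dihydroxy-2,2-dimethyl-4-oxohexahydro-1,3-benzodioxol-3a-yl]methyl benzoate, via potassium nitronate 21 (not isolated)
Conditions: KOtBu (1.05 equiv), THF, −20 °C; then dimethyldioxirane in acetone, −20 to 0 °C
Reagents that add atoms: dimethyldioxirane, CC1(C)OO1
Why: Oxidative Nef reaction; the nitro group is the most acidic site, so one equivalent of KOtBu gives nitronate 21, whose C=N bond is cleaved by oxygen transfer from the dioxirane with loss of nitrite. Low temperature and the poor leaving-group ability of the ketal oxygen on C1 should hold back β-elimination, and the C2 stereocentre disappears.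

Step 16
Reactants: 22 [(3aS,6R,7R,7aS)-6,7-dihydroxy-2,2-dimethyl-4-oxohexahydro-1,3-benzodioxol-3a-yl]methyl benzoate; 3 benzoyl chloride
Product: 24 [(3aS,6R,7R,7aS)-7-(benzoyloxy)-6-hydroxy-2,2-dimethyl-4-oxohexahydro-1,3-benzodioxol-3a-yl]methyl benzoate, via dibutylstannylene acetal 23 (not isolated)
Conditions: Bu2SnO (1.1 equiv), MeOH, reflux, then evaporation; BzCl (1.05 equiv), 1,4-dioxane, rt
Reagents that add atoms: benzoyl chloride (3), O=C(Cl)c1ccccc1
Why: Tin-mediated regioselective monoacylation; in the chair that keeps CH2OBz equatorial, O5 is equatorial and O4 axial, and the cis-diol stannylene acetal 23 is acylated at the equatorial oxygen, as in the corresponding reaction of galactopyranoside 3,4-diols. No amine base is present, which should spare the β-hydroxy ketone from dehydration.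

Step 17
Reactants: 24 [(3aS,6R,7R,7aS)-7-(benzoyloxy)-6-hydroxy-2,2-dimethyl-4-oxohexahydro-1,3-benzodioxol-3a-yl]methyl benzoate
Product: 25 [(1S,2S,3R,4R)-3-(benzoyloxy)-1,2,4-trihydroxy-6-oxocyclohexyl]methyl benzoate (CNP0127041.1)
Conditions: CF3CO2H–H2O (9:1), 0 °C
Reagents that add atoms: none
Why: Acid hydrolysis of the isopropylidene ketal; in cold aqueous trifluoroacetic acid acyl migration is slow and the β-hydroxy ketone should survive, and no stereocentre is affected.

## Compound list

1 | L-erythrulose, (3S)-1,3,4-trihydroxybutan-2-one | OCC(=O)[C@@H](O)CO | starting material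
2 | 1-[(4S)-2,2-dimethyl-1,3-dioxolan-4-yl]-2-hydroxyethan-1-one | OCC(=O)[C@@H]1COC(C)(C)O1 | intermediate
3 | benzoyl chloride | O=C(Cl)c1ccccc1 | starting material
4 | 2-[(4S)-2,2-dimethyl-1,3-dioxolan-4-yl]-2-oxoethyl benzoate | O=C(OCC(=O)[C@@H]1COC(C)(C)O1)c1ccccc1 | intermediate
5 | nitromethane | C[N+](=O)[O-] | starting material
6 | (2S)-2-[(4S)-2,2-dimethyl-1,3-dioxolan-4-yl]-2-hydroxy-3-nitropropyl benzoate | O=C(OC[C@@](O)(C[N+](=O)[O-])[C@@H]1COC(C)(C)O1)c1ccccc1 | intermediate
7 | (2S,3S)-2,3,4-trihydroxy-2-(nitromethyl)butyl benzoate | O=C(OC[C@@](O)(C[N+](=O)[O-])[C@@H](O)CO)c1ccccc1 | intermediate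
8 | (2S,3S)-4-[(tert-butyldimethylsilyl)oxy]-2,3-dihydroxy-2-(nitromethyl)butyl benzoate | O=C(OC[C@@](O)(C[N+](=O)[O-])[C@@H](O)CO[Si](C)(C)C(C)(C)C)c1ccccc1 | intermediate
9 | [(4S,5S)-5-{[(tert-butyldimethylsilyl)oxy]methyl}-2,2-dimethyl-4-(nitromethyl)-1,3-dioxolan-4-yl]methyl benzoate | [O-][N+](=O)C[C@@]1(COC(=O)c2ccccc2)OC(C)(C)O[C@H]1CO[Si](C)(C)C(C)(C)C | intermediate
10 | [(4S,5S)-5-(hydroxymethyl)-2,2-dimethyl-4-(nitromethyl)-1,3-dioxolan-4-yl]methyl benzoate | [O-][N+](=O)C[C@@]1(COC(=O)c2ccccc2)OC(C)(C)O[C@H]1CO | intermediate
11 | [(4S,5R)-5-formyl-2,2-dimethyl-4-(nitromethyl)-1,3-dioxolan-4-yl]methyl benzoate | [O-][N+](=O)C[C@@]1(COC(=O)c2ccccc2)OC(C)(C)O[C@H]1C=O | intermediate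
12 | methyl (triphenyl-λ5-phosphanylidene)acetate | COC(=O)C=P(c1ccccc1)(c1ccccc1)c1ccccc1 | starting material
13 | methyl (2Z)-3-[(4S,5S)-5-[(benzoyloxy)methyl]-2,2-dimethyl-5-(nitromethyl)-1,3-dioxolan-4-yl]prop-2-enoate | [O-][N+](=O)C[C@@]1(COC(=O)c2ccccc2)OC(C)(C)O[C@H]1/C=C\C(=O)OC | intermediate
14 | (2Z)-3-[(4S,5S)-5-(hydroxymethyl)-2,2-dimethyl-5-(nitromethyl)-1,3-dioxolan-4-yl]prop-2-en-1-ol | [O-][N+](=O)C[C@@]1(CO)OC(C)(C)O[C@H]1/C=C\CO | intermediate
15 | methyl chloroformate | COC(=O)Cl | starting material
16 | (2Z)-3-[(4S,5S)-5-(hydroxymethyl)-2,2-dimethyl-5-(nitromethyl)-1,3-dioxolan-4-yl]prop-2-en-1-yl methyl carbonate | [O-][N+](=O)C[C@@]1(CO)OC(C)(C)O[C@H]1/C=C\COC(=O)OC | intermediate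
17 | [(4S,5S)-5-{(1Z)-3-[(methoxycarbonyl)oxy]prop-1-en-1-yl}-2,2-dimethyl-4-(nitromethyl)-1,3-dioxolan-4-yl]methyl benzoate (key-step precursor) | [O-][N+](=O)C[C@@]1(COC(=O)c2ccccc2)OC(C)(C)O[C@H]1/C=C\COC(=O)OC | intermediate
18 | allylpalladium nitronate zwitterion from 17 (allyl–Pd(PPh3)2 cation with its own C2 nitronate; drawn in the C3-bound form, phosphines omitted) | [O-][N+]([O-])=C[C@@]1(COC(=O)c2ccccc2)OC(C)(C)O[C@H]1/C=C\C[Pd+] | intermediate (not isolated)
19 | [(3aS,4S,7aS)-2,2-dimethyl-4-nitro-3a,4,5,7a-tetrahydro-1,3-benzodioxol-3a-yl]methyl benzoate (key-step product; 4R epimer equally usable) | [O-][N+](=O)[C@H]1CC=C[C@@H]2OC(C)(C)O[C@]12COC(=O)c1ccccc1 | intermediate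
20 | [(3aS,4S,6R,7R,7aS)-6,7-dihydroxy-2,2-dimethyl-4-nitrohexahydro-1,3-benzodioxol-3a-yl]methyl benzoate (4R epimer equally usable) | [O-][N+](=O)[C@H]1C[C@@H](O)[C@@H](O)[C@@H]2OC(C)(C)O[C@]12COC(=O)c1ccccc1 | intermediate
21 | potassium nitronate of 20 | [K+].[O-][N+]([O-])=C1C[C@@H](O)[C@@H](O)[C@@H]2OC(C)(C)O[C@]12COC(=O)c1ccccc1 | intermediate (not isolated)
22 | [(3aS,6R,7R,7aS)-6,7-dihydroxy-2,2-dimethyl-4-oxohexahydro-1,3-benzodioxol-3a-yl]methyl benzoate | O=C1C[C@@H](O)[C@@H](O)[C@@H]2OC(C)(C)O[C@]12COC(=O)c1ccccc1 | intermediate
23 | O4,O5-dibutylstannylene acetal of 22 | O=C1C[C@H]3O[Sn](CCCC)(CCCC)O[C@H]3[C@@H]2OC(C)(C)O[C@]12COC(=O)c1ccccc1 | intermediate (not isolated)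
24 | [(3aS,6R,7R,7aS)-7-(benzoyloxy)-6-hydroxy-2,2-dimethyl-4-oxohexahydro-1,3-benzodioxol-3a-yl]methyl benzoate | O=C1C[C@@H](O)[C@@H](OC(=O)c2ccccc2)[C@@H]2OC(C)(C)O[C@]12COC(=O)c1ccccc1 | intermediate
25 | [(1S,2S,3R,4R)-3-(benzoyloxy)-1,2,4-trihydroxy-6-oxocyclohexyl]methyl benzoate (CNP0127041.1) | O=C(OC[C@@]1(O)C(=O)C[C@@H](O)[C@@H](OC(=O)c2ccccc2)[C@@H]1O)c1ccccc1 | target

## Step count and least certain steps

Total step count: 17. Longest linear sequence: 17 steps, from 1 to 25; all other inputs are commercial reagents.

Step 13 (key step). The most likely failures are: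
- isomerisation of the anti allyl complex to the syn complex before ring closure, after which only elimination to a diene or capture by methanol remains;
- β-elimination of the C1 ketal oxygen from the nitronate;
- intermolecular allylation at higher concentration.

The fallback closes the ring at the alkene and not at C2–C3. It sets out from 13 and rejoins the route at 19. Intermolecular Tsuji–Trost allylation of the nitromethyl carbon of 13 with allyl methyl carbonate and Pd(PPh3)4 should give the C2-allyl nitro enoate F1. Ring-closing metathesis of F1 with the second-generation Grubbs catalyst RuCl2(H2IMes)(PCy3)(=CHPh) then forms C4=C5 with loss of the acrylate end. The enoate geometry no longer matters, and the C7 benzoate of 13 is carried straight into 19.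

Step 3. The likely failure is insufficient facial discrimination at the ketone, made worse by reversibility of the nitroaldol addition, which lets the kinetic ratio drift towards an unknown equilibrium ratio; slow epimerisation at C6 is a lesser risk. The fallback changes the controlling group. It sets out from 1 and rejoins at 7. Compound 1 is ketalised with 1,1-dimethoxycyclohexane to the cyclohexylidene ketal F2, benzoylated to the ketone F3 and submitted to the Henry addition to give the nitro alcohol F4. The larger spiro ketal should increase the bias of the Felkin–Anh arrangement. The aqueous acetic acid hydrolysis of step 4 then removes the ketal and returns triol 7, so the detour costs no step. In either series the unwanted C1 epimer can be returned to the ketone by base-induced retro-Henry cleavage and recycled.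

Step 11. The likely failure is incomplete discrimination between the two primary hydroxyls, giving the bis-carbonate and the C7 carbonate beside 16. The fallback removes the need for discrimination. It sets out from 14 and rejoins at 19. Exhaustive benzoylation of 14 (BzCl, pyridine, DMAP) gives the dibenzoate F5, whose allylic benzoate serves as the leaving group. With Pd(PPh3)4 and DBU as external base in THF it should ionise to the same zwitterion 18 and close to 19. The price is that the nitronate is exposed to a stoichiometric base.

Step 15. The likely failures are β-elimination of the C1 oxygen once the nitronate is formed with a strong base, oxidation of the free carbinols by excess dioxirane, and attack of alkoxide on the C7 benzoate. The fallback avoids both the strong base and the external oxidant. It sets out from 20 and rejoins at 22. Under nitrosating conditions (NaNO2, AcOH, DMSO, 35 °C) the small equilibrium amount of nitronate is nitrosated to the geminal nitroso nitro compound F6, which collapses to ketone 22 in the weakly acidic medium.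

Step 16. The likely failures are dehydration of the β-hydroxy ketone to the conjugated enone while the stannylene is formed under heating, and some acylation at O4, which would make that elimination easy. The fallback changes the order so that no ketone is present during acylation. It sets out from 20 and rejoins at 24. Compound 20 is converted with Bu2SnO into the stannylene acetal F7 and benzoylated to the nitro monobenzoate F8. F8 is then taken through the nitrosative Nef conditions above, by way of the nitroso nitro compound F9, to 24. The price is that the regioselectivity of the tin step then depends on the conformation of the nitro-substituted ring, which is less predictable than that of 22.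

## Further compounds

F1 | step 13 | methyl (2Z)-3-[(4S,5S)-5-[(benzoyloxy)methyl]-2,2-dimethyl-5-(1-nitrobut-3-en-1-yl)-1,3-dioxolan-4-yl]prop-2-enoate (one C2 epimer drawn, both serve) | [O-][N+](=O)[C@@H](CC=C)[C@@]1(COC(=O)c2ccccc2)OC(C)(C)O[C@H]1/C=C\C(=O)OC
F2 | step 3 | 2-hydroxy-1-[(2S)-1,4-dioxaspiro[4.5]decan-2-yl]ethan-1-one | OCC(=O)[C@@H]1COC2(CCCCC2)O1
F3 | step 3 | 2-[(2S)-1,4-dioxaspiro[4.5]decan-2-yl]-2-oxoethyl benzoate | O=C(OCC(=O)[C@@H]1COC2(CCCCC2)O1)c1ccccc1
F4 | step 3 | (2S)-2-[(2S)-1,4-dioxaspiro[4.5]decan-2-yl]-2-hydroxy-3-nitropropyl benzoate | O=C(OC[C@@](O)(C[N+](=O)[O-])[C@@H]1COC2(CCCCC2)O1)c1ccccc1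
F5 | step 11 | (2Z)-3-[(4S,5S)-5-[(benzoyloxy)methyl]-2,2-dimethyl-5-(nitromethyl)-1,3-dioxolan-4-yl]prop-2-en-1-yl benzoate | [O-][N+](=O)C[C@@]1(COC(=O)c2ccccc2)OC(C)(C)O[C@H]1/C=C\COC(=O)c1ccccc1
F6 | step 15 | [(3aS,6R,7R,7aS)-6,7-dihydroxy-2,2-dimethyl-4-nitro-4-nitrosohexahydro-1,3-benzodioxol-3a-yl]methyl benzoate (not isolated; configuration at the nitroso-bearing carbon not defined) | O=NC1([N+](=O)[O-])C[C@@H](O)[C@@H](O)[C@@H]2OC(C)(C)O[C@]12COC(=O)c1ccccc1
F7 | step 16 | O4,O5-dibutylstannylene acetal of 20 (not isolated) | [O-][N+](=O)[C@H]1C[C@H]3O[Sn](CCCC)(CCCC)O[C@H]3[C@@H]2OC(C)(C)O[C@]12COC(=O)c1ccccc1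
F8 | step 16 | [(3aS,4S,6R,7R,7aS)-7-(benzoyloxy)-6-hydroxy-2,2-dimethyl-4-nitrohexahydro-1,3-benzodioxol-3a-yl]methyl benzoate | [O-][N+](=O)[C@H]1C[C@@H](O)[C@@H](OC(=O)c3ccccc3)[C@@H]2OC(C)(C)O[C@]12COC(=O)c1ccccc1
F9 | step 16 | [(3aS,6R,7R,7aS)-7-(benzoyloxy)-6-hydroxy-2,2-dimethyl-4-nitro-4-nitrosohexahydro-1,3-benzodioxol-3a-yl]methyl benzoate (not isolated; configuration at the nitroso-bearing carbon not defined) | O=NC1([N+](=O)[O-])C[C@@H](O)[C@@H](OC(=O)c3ccccc3)[C@@H]2OC(C)(C)O[C@]12COC(=O)c1ccccc1
A1 | alternative 1 | furan | c1ccoc1
A2 | alternative 1 | 2-bromoprop-2-enal (2-bromoacrolein) | C=C(Br)C=O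
A3 | alternative 1 | (1S,2S,4S)-2-bromo-7-oxabicyclo[2.2.1]hept-5-ene-2-carbaldehyde (formyl exo) | O=C[C@]1(Br)C[C@H]2C=C[C@@H]1O2
A4 | alternative 2 | (4S,5R)-4-[(2R)-2-{[tert-butyl(dimethyl)silyl]oxy}but-3-en-1-yl]-5-ethenyl-2,2-dimethyl-1,3-dioxan-5-ol | C=C[C@@]1(O)COC(C)(C)O[C@H]1C[C@@H](O[Si](C)(C)C(C)(C)C)C=C
A5 | alternative 2 | (4aR,7R,8aS)-7-{[tert-butyl(dimethyl)silyl]oxy}-2,2-dimethyl-4a,7,8,8a-tetrahydro-4H-1,3-benzodioxin-4a-ol | O[C@]12COC(C)(C)O[C@H]1C[C@@H](O[Si](C)(C)C(C)(C)C)C=C2
A6 | alternative 3 | methyl 6-deoxyhex-5-enopyranoside with the C5 benzoate, the C1/C6 isopropylidene ketal and the C7 benzoyloxymethyl branch of the target (target numbering; methoxy trans to the neighbouring benzoate) | C=C1O[C@H](OC)[C@@H](OC(=O)c2ccccc2)[C@@H]2OC(C)(C)O[C@]12COC(=O)c1ccccc1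
A7 | alternative 3 | [(3aS,6R,7R,7aS)-7-(benzoyloxy)-6-hydroxy-2,2-dimethyl-4-oxohexahydro-1,3-benzodioxol-3a-yl]methyl benzoate (identical with 24) | O=C1C[C@@H](O)[C@@H](OC(=O)c2ccccc2)[C@@H]2OC(C)(C)O[C@]12COC(=O)c1ccccc1
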